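**Small charge.** A small charge of G, 0.10 M in maple, yields X hesitantly under held L, and larch at 0.15 M does the same. The flask takes 0.20 M, and no L is dissolved at the start.

| flask | G | L | remark | time |
|---|---|---|---|---|
| maple | 0.10 M | 120 mM (held) | run made earlier |  |
| larch | 0.15 M | 120 mM (held) | run made earlier |  |
| flask | 0.20 M | 120 mM (held) |  | 30 min |

| maple: time / min | maple: X / % | larch: time / min | larch: X / % |
|---|---|---|---|
| 5.00 | 1.5 | 2.00 | 0 |
| 10.0 | 1.3 | 6.00 | 1.3 |
| 15.0 | 3.3 | 12.0 | 2.5 |
| 20.0 | 4.8 | 15.0 | 2.6 |
| 25.0 | 7.1 | 25.0 | 6.5 |

(standard deviation of a reading: 0.5 percentage points)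

* amount of X at 30 min, in percent of the G charged
* the change that raises the amount of X at 30 min, in percent of the G charged most ("none" if none brings more than 2 percentage points) (Tuesday's / Friday's / none)
* amount of X at 30 min, in percent of the G charged, after Friday's

- the analysis behind the earlier runs scatters by 0.5 percentage points, standard deviation
- at the start none of L is in solution

- Tuesday's: doubling the saturation concentration of L, all else as stated
- Friday's: doubling the transfer coefficient of L, all else as stated

**Slope, lag.** From 15.0 min to 25.0 min the two runs gain on average 3.9 percentage points. Call the lag (induction period) the time at which this late straight line of X, run backwards, meets zero; read from the runs, 7.34 min.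

**Four settings.** G: the last readings differ by 0.6 points, near the scatter of 0.5 points, so by hand the larger charge keeps the same percent line. Time: my line reaches 8.73 % at 30 min. Friday's doubles the transfer coefficient of L: if the lag is the filling of the solution, that halves the lag and gains 1.4 points. Tuesday's doubles the saturation concentration of L: if the rate follows dissolved L, the slope doubles and the gain equals 8.73 %, so by hand it gains more than Friday's.

**Forecast.** The forecast gives 8.7 %, Tuesday's and 10 %, holding that “Doubling saturation doubles dissolved L throughout”.

**Result.** The flask gives 8.54 %, with Tuesday's best at 5.8 points against 3.3 points, and 11.8 % after Friday's. Here J is dissolved L: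

    L ⇌ J, rate k1*(csat - [J]) (kL = 0.0410 min⁻¹)
    G + J → X (k = 0.0750 M⁻¹ min⁻¹)
    J + X → D (k = 0.180 M⁻¹ min⁻¹)

At 30 min the flask still holds 90.4 % of its G, and D stands at 1.10 %. The line from the lag lies 0.19 points above the flask's X. Carried to the neighbour, the same flask read at 2.0 h, the same lag and slope give 43.4 %, but that neighbour holds X 22.3 % and D 25.7 %.

The data were computed for an exercise; noise was put on by code.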